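In the five-membered ring of the target (C1 carbonyl, C2=C3 alkene, C4 acetoxy carbon, C5 fully substituted carbinol), the neighbours C1 and C5 form an alpha-ketol, so their bond is an acyloin bond. The route cuts this bond back to a C1 aldehyde and a C5 ketone. One carbene-catalysed crossed benzoin closure should form C1–C5, close the cyclopentanone and create the C5 stereocentre. The precursor is a 20-carbon 5-oxoaldehyde. Its oxygens at C4 and at the side-chain carbinol C1' are tied into an acetonide, giving a trans-4,6-disubstituted 1,3-dioxan-5-one. This exposes the ketone and channels closure into a cis-fused bicycle, which places the C5 hydroxyl trans to the C4 oxygen.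

Key step: step 5

Remark on numbering: the target numbering (C1–C5, C1') is used for all intermediates beside their systematic names.
Assumption: the C=N geometry of hydrazones 6 and 9, the enaminol geometry of 12 and the ozonide carbon of 10 are left undefined. These elements disappear before the next isolated compound and have no bearing on C4, C5 or C1'.

Step 1
Reactants: 1 2,2-dimethyl-1,3-dioxan-5-one; 2 (S)-1-amino-2-(methoxymethyl)pyrrolidine (SAMP)
Product: 3 (S)-N-(2,2-dimethyl-1,3-dioxan-5-ylidene)-2-(methoxymethyl)pyrrolidin-1-amine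
Conditions: cyclohexane, Dean–Stark trap, reflux
Reagents that add atoms: none
Why: Hydrazone condensation of an unhindered ketone with a 1,1-dialkylhydrazine, driven by azeotropic water removal, attaches the auxiliary that later sets C1' and C4; no stereocentre is formed.

Step 2
Reactants: 3 SAMP hydrazone of 1; 4 1-iodotetradecane
Product: 6 (S)-N-[(4S)-2,2-dimethyl-4-tetradecyl-1,3-dioxan-5-ylidene]-2-(methoxymethyl)pyrrolidin-1-amine, via lithium azaenolate 5 (not isolated)
Conditions: t-BuLi, THF, −78 °C; then 4, −100 °C → rt
Reagents that add atoms: none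
Why: Enders SAMP hydrazone alkylation: the methoxy-chelated lithium azaenolate 5 should meet the primary iodide (SN2) only on its unshielded face, which sets the future C1' as (S).

Step 3
Reactants: 6 monoalkylated hydrazone; 7 4-iodobut-1-ene
Product: 9 (S)-N-[(4S,6S)-4-(but-3-enyl)-2,2-dimethyl-6-tetradecyl-1,3-dioxan-5-ylidene]-2-(methoxymethyl)pyrrolidin-1-amine, via lithium azaenolate 8 (not isolated)
Conditions: t-BuLi, THF, −78 °C; then 7, −100 °C → rt
Reagents that add atoms: none
Why: Second Enders SAMP hydrazone alkylation: metalation takes place at the unsubstituted alpha' carbon, and the same auxiliary face rule should make the future C4 (S), that is, trans to the tetradecyl chain.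

Step 4
Reactants: 9 bisalkylated hydrazone
Product: 11 3-[(4S,6S)-2,2-dimethyl-5-oxo-6-tetradecyl-1,3-dioxan-4-yl]propanal (the 4,6-O-isopropylidene derivative of (4S,6S)-4,6-dihydroxy-5-oxoicosanal), via keto ozonide 10 (not isolated)
Conditions: O3, CH2Cl2, −78 °C; then Me2S, −78 °C → rt
Reagents that add atoms: ozone, [O-][O+]=O
Why: Ozonolysis with reductive work-up cleaves the electron-rich C=N bond to the C5 ketone and the terminal alkene to the C1 aldehyde in one cold, neutral operation, so neither alpha-oxygenated stereocentre should epimerise.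

Step 5
Reactants: 11 keto aldehyde
Product: 13 (4S,4aR,7aS)-4a-hydroxy-2,2-dimethyl-4-tetradecylhexahydrocyclopenta[d][1,3]dioxin-5-one (cis-fused; C4 S, C5 R, C1' S in target numbering), via Breslow enaminol 12 (not isolated)
Conditions: 2-(pentafluorophenyl)-6,7-dihydro-5H-pyrrolo[2,1-c][1,2,4]triazol-2-ium tetrafluoroborate (15 mol %), i-Pr2NEt (15 mol %), toluene (0.02 M), Ar, rt
Reagents that add atoms: none
Why: The triazolylidene adds to the C1 aldehyde and a proton shift gives enaminol 12, whose nucleophilic C1 attacks the C5 ketone, after which the alkoxide expels the carbene and leaves the ketol. This is the known carbene-catalysed intramolecular crossed aldehyde–ketone benzoin reaction, which is also documented for ring ketones that carry the aldehyde chain on their alpha carbon. The cyclopentanone closes in a 5-exo-trig mode. C5 is set by the substrate: the short C3–C2–C1 tether reaches the ketone best from the face on which it sits, which in the trans-dioxanone is also the face away from the tetradecyl chain, so the cis-fused bicycle should form with the C5 hydroxyl syn to H–C4 and therefore trans to O–C4, and because the step is reversible the more strained trans-fused isomer can revert. Chemoselectivity is inherent, because only the aldehyde can become the acyl anion equivalent, and the ketone, with both alpha oxygens tied back in a six-membered ring, is unhindered and electrophilic. The acidic N-pentafluorophenyl salt needs only a catalytic tertiary amine, which should keep enolisation at C4 and C1' and aldol pathways slow, while high dilution suppresses intermolecular acyloin formation.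

Step 6
Reactants: 13 bicyclic ketol
Product: 14 (4S,4aR,7aS)-2,2-dimethyl-4-tetradecyl-4a,5-bis(trimethylsilyloxy)-4,4a,7,7a-tetrahydrocyclopenta[d][1,3]dioxine (C1=C2 silyl enol ether, C5 silyl ether)
Conditions: LiN(i-Pr)2 (2.5 equiv), Me3SiCl (5 equiv), THF, −78 → 0 °C
Reagents that add atoms: chlorotrimethylsilane, C[Si](C)(C)Cl
Why: Kinetic enolate O-silylation (silyl enol ether formation): C2 holds the only alpha hydrogens because C5 is fully substituted, the tertiary alkoxide is capped in the same pot, and the basic medium spares the strained acetonide that a silyl triflate might open.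

Step 7
Reactants: 14 bis-silyl compound
Product: 15 (4S,4aR,7aS)-2,2-dimethyl-4-tetradecyl-4a-(trimethylsilyloxy)-4a,7a-dihydrocyclopenta[d][1,3]dioxin-5(4H)-one (C2=C3 enone)
Conditions: Pd(OAc)2 (1.1 equiv), MeCN, rt
Reagents that add atoms: none
Why: Saegusa–Ito oxidation: divalent palladium replaces silicon to give the C2-palladated ketone, and beta-hydride elimination from C3 should release the C2=C3 enone and zerovalent palladium without touching the three stereocentres.

Step 8
Reactants: 15 silyloxy enone
Product: 16 (4S,5S,9S)-9-hydroxy-2,2-dimethyl-4-tetradecyl-1,3-dioxaspiro[4.4]non-7-en-6-one (acetonide now on O–C5 and O–C1', C4 hydroxyl free; same spatial arrangement as 15, with the C5 descriptor changed only by priority rules)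
Conditions: camphorsulfonic acid (10 mol %), acetone containing 1 % water, rt
Reagents that add atoms: none
Why: Acid-catalysed silyl ether cleavage followed by thermodynamic acetonide migration: once O–C5 is free, the 1,3-dioxane, strained by its trans 4,6-substituents against an axial methyl group, should re-close as the five-membered dioxolane on O–C5 and O–C1', and because the trans C4/C5 diol cannot be bridged, only the C4 hydroxyl stays free.

Step 9
Reactants: 16 spiro acetonide alcohol
Product: 17 (4S,5R,9S)-2,2-dimethyl-6-oxo-4-tetradecyl-1,3-dioxaspiro[4.4]non-7-en-9-yl acetate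
Conditions: Ac2O, pyridine, DMAP (cat.), CH2Cl2, 0 °C
Reagents that add atoms: acetic anhydride, CC(=O)OC(C)=O
Why: DMAP-catalysed acylation of the single free secondary alcohol under cold, weakly basic conditions that are standard for 4-hydroxycyclopentenones; C4 keeps its configuration because only the O–H bond reacts.

Step 10
Reactants: 17 acetonide acetate
Product: 18 (4S,5R)-4-acetoxy-5-hydroxy-5-[(1S)-1-hydroxypentadecyl]cyclopent-2-en-1-one (target)
Conditions: TFA–H2O (9:1), CH2Cl2, 0 °C
Reagents that add atoms: none
Why: Acid hydrolysis of an isopropylidene acetal; the acetate and the electron-poor allylic C4–O bond should tolerate cold aqueous acid, and an acidic rather than basic medium suppresses acetyl migration to O–C1'.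

Compound list
1 | 2,2-dimethyl-1,3-dioxan-5-one | CC1(C)OCC(=O)CO1 | starting material
2 | (S)-1-amino-2-(methoxymethyl)pyrrolidine (SAMP) | COC[C@@H]1CCCN1N | starting material
3 | SAMP hydrazone of 1 | COC[C@@H]1CCCN1N=C2COC(C)(C)OC2 | intermediate
4 | 1-iodotetradecane | CCCCCCCCCCCCCCI | starting material
5 | lithium azaenolate of 3 (not isolated) | [Li+].COC[C@@H]1CCCN1[N-]C2=COC(C)(C)OC2 | intermediate
6 | (4S)-4-tetradecyl SAMP hydrazone | CCCCCCCCCCCCCC[C@@H]1OC(C)(C)OCC1=NN2CCC[C@H]2COC | intermediate
7 | 4-iodobut-1-ene | C=CCCI | starting material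
8 | lithium azaenolate of 6 (not isolated) | [Li+].CCCCCCCCCCCCCC[C@@H]1OC(C)(C)OC=C1[N-]N2CCC[C@H]2COC | intermediate
9 | (4S,6S)-4-(but-3-enyl)-6-tetradecyl SAMP hydrazone | CCCCCCCCCCCCCC[C@@H]1OC(C)(C)O[C@@H](CCC=C)C1=NN2CCC[C@H]2COC | intermediate
10 | (4S,6S)-2,2-dimethyl-4-tetradecyl-6-[2-(1,2,4-trioxolan-3-yl)ethyl]-1,3-dioxan-5-one (not isolated) | CCCCCCCCCCCCCC[C@@H]1OC(C)(C)O[C@@H](CCC2OCOO2)C1=O | intermediate
11 | 3-[(4S,6S)-2,2-dimethyl-5-oxo-6-tetradecyl-1,3-dioxan-4-yl]propanal | CCCCCCCCCCCCCC[C@@H]1OC(C)(C)O[C@@H](CCC=O)C1=O | intermediate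
12 | Breslow enaminol from 11 and the triazolylidene (not isolated) | CCCCCCCCCCCCCC[C@@H]1OC(C)(C)O[C@@H](CCC(O)=C2N(c3c(F)c(F)c(F)c(F)c3F)N=C4CCCN24)C1=O | intermediate
13 | (4S,4aR,7aS)-4a-hydroxy-2,2-dimethyl-4-tetradecylhexahydrocyclopenta[d][1,3]dioxin-5-one | CCCCCCCCCCCCCC[C@@H]1OC(C)(C)O[C@H]2CCC(=O)[C@@]12O | intermediate
14 | bis(trimethylsilyl) derivative of 13 (C1=C2 enol ether, C5 ether) | CCCCCCCCCCCCCC[C@@H]1OC(C)(C)O[C@H]2CC=C(O[Si](C)(C)C)[C@@]12O[Si](C)(C)C | intermediate
15 | (4S,4aR,7aS)-2,2-dimethyl-4-tetradecyl-4a-(trimethylsilyloxy)-4a,7a-dihydrocyclopenta[d][1,3]dioxin-5(4H)-one | CCCCCCCCCCCCCC[C@@H]1OC(C)(C)O[C@H]2C=CC(=O)[C@@]12O[Si](C)(C)C | intermediate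
16 | (4S,5S,9S)-9-hydroxy-2,2-dimethyl-4-tetradecyl-1,3-dioxaspiro[4.4]non-7-en-6-one | CCCCCCCCCCCCCC[C@@H]1OC(C)(C)O[C@]12C(=O)C=C[C@@H]2O | intermediate
17 | (4S,5R,9S)-2,2-dimethyl-6-oxo-4-tetradecyl-1,3-dioxaspiro[4.4]non-7-en-9-yl acetate | CCCCCCCCCCCCCC[C@@H]1OC(C)(C)O[C@]12C(=O)C=C[C@@H]2OC(C)=O | intermediate
18 | (4S,5R)-4-acetoxy-5-hydroxy-5-[(1S)-1-hydroxypentadecyl]cyclopent-2-en-1-one | CCCCCCCCCCCCCC[C@H](O)[C@]1(O)C(=O)C=C[C@@H]1OC(C)=O | target

Total step count: 10. Longest linear sequence: 10 steps (from 1).

Steps most likely to fail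

Step 5. The closure may be slower than three competing processes: amine-mediated enolisation of the dioxanone (drift of the trans isomer towards the cis isomer), aldol chemistry of the aldehyde, and intermolecular acyloin formation. The fallback sets out from 11 and comes back at 13. It makes the same C1–C5 bond reductively instead of by umpolung. SmI2 (divalent samarium) in THF/t-BuOH at −78 °C should reduce the aldehyde first. Its ketyl then adds to the C5 ketone in a pinacol cyclisation under the same cis-fusion constraint and gives (4S,4aR,5S,7aS)-2,2-dimethyl-4-tetradecylhexahydrocyclopenta[d][1,3]dioxine-4a,5-diol F1. Parikh–Doering oxidation (SO3·pyridine, DMSO, Et3N) of its only secondary carbinol then leads to 13.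

Step 8. The acetonide equilibrium may stop short of the dioxolane, or water may strip the acetonide altogether, so the C4 hydroxyl would not be singled out. The fallback sets out from 15 and comes back at 18, and it uses no protecting-group relay. TFA–H2O removes the silyl ether and the acetonide to give (4S,5R)-4,5-dihydroxy-5-[(1S)-1-hydroxypentadecyl]cyclopent-2-en-1-one F2. Immobilised Candida antarctica lipase B with vinyl acetate in MTBE should then acetylate the ring allylic carbinol, since 4-hydroxycyclopentenones are established lipase substrates. The tertiary C5 hydroxyl is a poor substrate, as is the C1' carbinol, which is wedged between a quaternary carbon and the long chain. This gives 18 directly.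

Step 3. The basic azaenolate may dehydrohalogenate the homoallylic iodide (E2). That would return 6 and, if long reaction times or warming are needed, could erode the trans selectivity. The fallback sets out from 6 and comes back at 11.
- Azaenolate 8 is alkylated with tert-butyl(3-iodopropoxy)dimethylsilane, an iodide without activated beta hydrogens, to give (S)-N-[(4S,6S)-4-[3-(tert-butyldimethylsilyloxy)propyl]-2,2-dimethyl-6-tetradecyl-1,3-dioxan-5-ylidene]-2-(methoxymethyl)pyrrolidin-1-amine F3.
- Saturated aqueous oxalic acid/Et2O cleaves the hydrazone to (4S,6S)-4-[3-(tert-butyldimethylsilyloxy)propyl]-2,2-dimethyl-6-tetradecyl-1,3-dioxan-5-one F4.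
- Pyridine-buffered HF·pyridine in THF frees (4S,6S)-4-(3-hydroxypropyl)-2,2-dimethyl-6-tetradecyl-1,3-dioxan-5-one F5.
- Dess–Martin periodinane oxidises F5 to 11.

Further compounds
F1 | step 5 | (4S,4aR,5S,7aS)-2,2-dimethyl-4-tetradecylhexahydrocyclopenta[d][1,3]dioxine-4a,5-diol | CCCCCCCCCCCCCC[C@@H]1OC(C)(C)O[C@H]2CC[C@H](O)[C@@]12O
F2 | step 8 | (4S,5R)-4,5-dihydroxy-5-[(1S)-1-hydroxypentadecyl]cyclopent-2-en-1-one | CCCCCCCCCCCCCC[C@H](O)[C@]1(O)C(=O)C=C[C@@H]1O
F3 | step 3 | (S)-N-[(4S,6S)-4-[3-(tert-butyldimethylsilyloxy)propyl]-2,2-dimethyl-6-tetradecyl-1,3-dioxan-5-ylidene]-2-(methoxymethyl)pyrrolidin-1-amine | CCCCCCCCCCCCCC[C@@H]1OC(C)(C)O[C@@H](CCCO[Si](C)(C)C(C)(C)C)C1=NN2CCC[C@H]2COC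
F4 | step 3 | (4S,6S)-4-[3-(tert-butyldimethylsilyloxy)propyl]-2,2-dimethyl-6-tetradecyl-1,3-dioxan-5-one | CCCCCCCCCCCCCC[C@@H]1OC(C)(C)O[C@@H](CCCO[Si](C)(C)C(C)(C)C)C1=O
F5 | step 3 | (4S,6S)-4-(3-hydroxypropyl)-2,2-dimethyl-6-tetradecyl-1,3-dioxan-5-one | CCCCCCCCCCCCCC[C@@H]1OC(C)(C)O[C@@H](CCCO)C1=O
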